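1. We count in fractions of the charge: p of target, e of isomer, a of starting material left, and b of coupling partner left, each of its own charge. Taking one coupling partner per starting material, equal charges give a = b = one minus p minus e.

| setting | delta | theta | flask |
|---|---|---|---|
| starting material | 0.020 M | 0.020 M | 0.020 M |
| coupling partner | 0.020 M | 0.020 M | 0.0200 M |
| free catalyst | 100 µM | 67 µM | 100 µM |
| impurity | 29 µM | 29 µM | 29 µM |
| remark | the very flask that is asked about, followed so far | run made earlier |  |
| time |  |  | 3.0 h |

| run | time / min | target / % | isomer of the product / % |
|---|---|---|---|
| delta | 20.0 | 21 | 28 |
| delta | 40.0 | 21 | 30 |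
| delta | 50.0 | 24 | 29 |
| delta | 80.0 | 20 | 32 |
| delta | 90.0 | 22 | 26 |
| theta | 10.0 | 27 | 16 |
| theta | 20.0 | 20 | 22 |
| theta | 40.0 | 22 | 25 |
| theta | 60.0 | 21 | 27 |
| theta | 120 | 23 | 28 |

(each reading ± 1.5 percentage points)

* amount of target at 3.0 h, in percent of the starting material charged
* amount of isomer of the product at 3.0 h, in percent of the starting material charged

2. Fastest rung: in the theta run, target stands at 27% by 10.0 min, above its later 23%, while isomer is at 16%. We read target as made first.

3. Middle rung: the theta isomer approaches 28%, and its distance from that level falls from 12 percentage points to 6 points, about half, in 10.0 min. That reading carries the scatter.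

4. Slowest rung: compare the forward rate, taken as going with a·b, with the back rate, taken as going with p. Their ratio starts large, while p is small, and drifts towards one, where p/(a·b) stops moving. The delta readings show that rest, with means of 21.6% target and 29.0% isomer. So p/(a·b) reads 0.885, our balance quotient, the reaction quotient at rest. The last theta reading, with 67 µM of free catalyst, gives 0.958.

5. The asked flask has the delta charges, and 3.0 h is far longer than that halving time, which was read in the theta run, with less free catalyst than the asked flask. So we commit to the delta means.

6. The forecast gives 22% target (19.5% to 24%) and 29.5% isomer (27.5% to 33%), noting that “the plateau doesn't depend on catalyst loading”.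

7. The flask gives 20.5% target and 28.8% isomer.

    starting material + coupling partner + free catalyst ⇌ target + free catalyst, rate k1*[starting material]*[coupling partner]*[free catalyst] forward; the back reaction follows from the equilibrium constant (K = 40.0 L mol⁻¹, k = 3.80 × 10⁵ L² mol⁻² min⁻¹)
    target + free catalyst ⇌ isomer of the product + free catalyst, rate k2*[free catalyst]*[target] forward; the back reaction follows from the equilibrium constant (K = 1.40, k = 1700 L mol⁻¹ min⁻¹)
    free catalyst + impurity → spent catalyst (k = 91000 L mol⁻¹ min⁻¹)

Left ten times as long, the flask still holds 20.5% target. Its balance quotient at 3.0 h is 0.800. With b counted against the partner's own charge, we scale the quotient with that charge, the other charges held, and so expect 2.21 at 0.050 M of coupling partner. The neighbour flask with that charge stands at 32.0% target, 23.1% starting material and 69.3% of its own charge of coupling partner, a quotient of 2.00.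

(All runs stem from a simulated flask with constants of no real substance, and the scatter is random.)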